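Assumption: 1, 3 and 5 are taken as purchasable; the Wittig ring closure is expected to give a mixture of alkene geometries, so 9 is drawn as its Z,Z isomer and the mixture is hydrogenated as it is.

## Analysis of the target

The target 11 is a 21-membered diaryl ether cyclophane. Ring A is a 1,3,5-trisubstituted benzene carrying one hydroxyl, the ether oxygen and chain carbon C14. Ring B is a hydroquinone: C1 carries the ether oxygen, C2 and C5 the hydroxyls, and C3 chain carbon C1. The two rings are bridged once by oxygen and once by a saturated, unbranched C14 chain. There is no stereocentre, and a ring this large and flexible should have no stable planar chirality, so nothing stereochemical has to be controlled. The sensitive part is ring B, a 2-aryloxyhydroquinone that air oxidises easily to the quinone, above all in base, so its oxygens should stay masked until the last step. The difficulties are the entropic cost of closing a 21-membered ring, a chain without any functional group to help bond formation, and an ether bond at ring B C1 that sits next to the C2 oxygen. The plan rests on the fact that both chain termini, C1 on ring B C3 and C14 on ring A, are benzylic CH2 groups. Each can therefore come from a formyl carbon on a preformed diaryl ether, and the twelve carbons C2 to C13 between them form a symmetrical unit that one bifunctional reagent can deliver.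

## Retrosynthetic reasoning

**11 to 10.** The three phenolic O–H bonds of 11 are traced back to O–CH3 bonds in the saturated macrocycle trimethyl ether 10. Methyl ethers are inert to copper catalysis, ylide chemistry and hydrogenation. Free phenols would protonate an ylide, and the free hydroquinone would not survive air and base. The forward reaction has to cleave three aryl methyl ethers without touching the diaryl ether. A Lewis-acid dealkylation does this, because only the methyl groups offer an sp3 carbon to the halide.

**10 to 9.** The bonds C1–C2 and C13–C14 of 10 are redrawn as double bonds, which gives the macrocyclic diene 9. This puts an olefination retron at each benzylic position. The forward step is a catalytic hydrogenation, which also makes the alkene geometry of 9 irrelevant.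

**9 to 4 and 6.** Both C=C bonds of 9 are cut at once. Each benzylic carbon becomes a formyl carbon of the diaryl ether dialdehyde 4, and C2 to C13 become the bis-phosphonium salt 6. The bis-ylide 7 made from 6 is the actual nucleophile, and the half-reacted ylide aldehyde 8 is the species that closes the ring. The cut is made here and not at the ether C–O bond because a ring-closing aryl ether coupling would have to form the most hindered bond of the molecule at high dilution. Olefination of an aldehyde by an ylide is fast, irreversible and blind to every other group present. The gain is convergence: the rigid half of the ring is made by an ordinary intermolecular coupling, and one symmetrical C12 piece supplies the rest. The forward reaction has to make the second olefination intramolecular and not chain-extending.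

**4 to 2 and 3.** The ether C–O bond at ring B C1 of 4 is cut on the ring B side of oxygen. This gives 3-bromo-2,5-dimethoxybenzaldehyde 2 as electrophile and 3-hydroxy-5-methoxybenzaldehyde 3 as nucleophile. The polarity is chosen this way because the ring B pattern with a halogen next to the C2 oxygen is available, and ring A is available as a phenol with the correct 1,3,5 pattern. The forward reaction is a copper-catalysed aryl ether coupling that must tolerate two formyl groups and one ortho methoxy group.

**2 to 1.** The O–CH3 bond at C2 of 2 is cut to give 3-bromo-2-hydroxy-5-methoxybenzaldehyde 1. The methylation comes before the coupling, because the free ortho hydroxyl of 1 would compete as a nucleophile and bind the copper catalyst.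

**6 to 5.** The two C–P bonds of 6 are cut to give 1,12-dibromododecane 5. The forward reaction is a double quaternisation at two primary carbons.

## Alternatives that were turned down

**Alternative 1:** ring B is built from a four-membered ring.
- Disconnection: the cyclobutenone A1 comes from a squarate ester, to which the ring A aryloxy group is added by addition–elimination and a 1-substituted vinyl group carrying the C14 chain by 1,2-addition.
- Forward key step: heating opens A1 to a dienylketene, the ketene carbon bonds to the terminal CH2 of the vinyl group in a 6π electrocyclisation, and tautomerisation gives the hydroquinone A2.
- For it: the substitution pattern of ring B follows from the connectivity of A1 alone. The aryl ether bond is made on an activated four-membered ring, with no hindered metal-catalysed coupling. On that bond this alternative is stronger than the chosen route.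
- Against it: ring B is built from scratch although its pattern is purchasable. A1 needs a functionalised alkenyl organometallic and a 1,2-addition next to an aryloxy leaving group, which invites substitution. A2 is a free, air-sensitive hydroquinone that must be protected. The macrocycle is still open and would need a separate alkyl–aryl coupling at the ring A bromide under high dilution.
- Comparison: the chosen strategy has a more demanding ether coupling, but it reaches the macrocyclisation substrate 4 in two steps and closes the ring with the same step that installs the chain.

**Alternative 2:** the bond from ring B C3 to chain C1 is disconnected at the ketone oxidation level.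
- Disconnection: the precursor is the 21-membered aryl macrolactone A3, in which the acid terminus of a chain attached to ring A esterifies the ring B phenol next to the ether oxygen.
- Forward key step: irradiation at 254 nm cleaves the aryl ester bond, and the tethered acyl radical recombines at the only free ortho carbon to give the ortho-hydroxyaryl ketone A4.
- For it: the ring is closed by lactonisation, a dependable unimolecular macrocyclisation. The tether and the blocked para position fix the regiochemistry of the C–C bond. On the reliability of the ring-closing event this alternative is at least as strong as the chosen route.
- Against it: escape of the radical pair from the solvent cage returns the phenol. A4 absorbs at the irradiation wavelength, and dilute photolysis is hard to scale. The ketone must later be reduced to CH2. The seco acid needs its own C–C bond construction at ring A and differentiated ring B oxygens.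
- Comparison: the chosen strategy forms both ring-to-chain bonds in one operation, at an oxidation level that needs only hydrogenation.

**Alternative 3:** the biogenetic bond, the ether C–O bond at ring B, is disconnected.
- Disconnection: the precursor is the resorcinol-tethered bromoquinone A5.
- Forward key step: with a mild base at high dilution a ring A phenoxide adds to the bromine-bearing quinone carbon, bromide leaves, and the 21-membered aryloxyquinone A6 results. A mild reduction of A6 would give 11.
- For it: the oxidation level of the target is reached directly. Ring B needs no protecting groups, the two ring A hydroxyls are equivalent, and no harsh demethylation is needed. On endgame economy this alternative is stronger.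
- Against it: the phenoxide is ambident, and its ring carbons can attack the quinone. The quinone also has two unsubstituted positions open to conjugate addition, and quinone/hydroquinone redox exchange and base sensitivity add further pathways. A5 itself needs a C14 chain joined to two different rings and a late oxidation next to a free resorcinol, so the total step count is no lower.
- Comparison: the chosen strategy closes the ring on robust, fully etherified intermediates, in a reaction where only formyl groups and ylide carbons can react.

Key step: step 4

## Route

Step 1
Reactants: 1 3-bromo-2-hydroxy-5-methoxybenzaldehyde
Product: 2 3-bromo-2,5-dimethoxybenzaldehyde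
Conditions: MeI, K2CO3, DMF, rt
Reagents that add atoms: iodomethane, CI
Why: Williamson ether synthesis; the phenol, acidified by the ortho formyl and ortho bromo groups, is deprotonated by carbonate and methylated at oxygen, while the aldehyde is not enolisable and stays untouched.

Step 2
Reactants: 2 3-bromo-2,5-dimethoxybenzaldehyde; 3 3-hydroxy-5-methoxybenzaldehyde
Product: 4 3-(3-formyl-5-methoxyphenoxy)-2,5-dimethoxybenzaldehyde
Conditions: CuI (10 mol%), picolinic acid (20 mol%), K3PO4, DMSO, 90 °C, argon
Reagents that add atoms: none
Why: Ullmann-type copper-catalysed diaryl ether synthesis; the picolinate ligand system accepts ortho-substituted aryl bromides, and the phosphate base is not nucleophilic, so the two non-enolisable formyl groups should survive. The bromine of 2 is the only halogen, so the ether can form only at ring B C1.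

Step 3
Reactants: 5 1,12-dibromododecane
Product: 6 dodecane-1,12-diylbis(triphenylphosphonium) dibromide
Conditions: PPh3 (2.5 equiv), MeCN, reflux; precipitation with Et2O, drying under vacuum
Reagents that add atoms: triphenylphosphine, c1ccccc1P(c1ccccc1)c1ccccc1
Why: Double SN2 quaternisation of the phosphine at two unhindered primary bromides; the dication salt should precipitate and must be dried thoroughly before ylide formation.

Step 4
Reactants: 4 3-(3-formyl-5-methoxyphenoxy)-2,5-dimethoxybenzaldehyde; 6 dodecane-1,12-diylbis(triphenylphosphonium) dibromide
Product: 9 (1Z,13Z)-macrocyclic diene trimethyl ether, via C12 bis-ylide 7 (not isolated), via seco ylide aldehyde 8 (not isolated)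
Conditions: 6, KN(SiMe3)2 (1.95 equiv), THF, 0 °C to rt; this solution and 4 in THF added at equal rates by syringe pump over 10 h to THF at rt (final about 2 mM), then 40 °C, 2 h
Reagents that add atoms: none
Why: This is a Wittig olefination run twice: each ylide carbon of 7 adds to a formyl carbon to give an oxaphosphetane, which collapses by cycloreversion to the alkene and triphenylphosphine oxide. The first, intermolecular olefination should occur mainly at the less hindered and more electrophilic ring A formyl group and give 8; the regioisomer from first attack at the ring B formyl group leads to the same macrocycle because the chain is symmetrical. The ring is closed by the second olefination, a 21-exo-trig addition of the remaining ylide carbon to the ring B formyl group, followed by collapse of the oxaphosphetane so that C1=C2 ends up inside the ring. The closest known reaction type is the bis-Wittig cyclisation of aromatic dialdehydes with α,ω-bis-ylides used for cyclophanes. No stereocentre is formed; the lithium-free potassium conditions favour Z alkenes from the unstabilised ylide, but the geometry is of no consequence because step 5 removes it. The selectivity that matters is ring closure over chain growth, and it is secured by adding both components at matched rates, so that each stays at a very low stationary concentration and in 1:1 ratio, by the meta relationship of both formyl groups to the bent ether hinge, which a flexible twelve-carbon tether spans without strain, and by the irreversibility of each olefination. A slight deficit of base avoids free amide, which would add to the aldehydes.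

Step 5
Reactants: 9 (1Z,13Z)-macrocyclic diene trimethyl ether
Product: 10 saturated macrocycle trimethyl ether
Conditions: H2 (1 atm), 10% Pd/C, EtOAc, rt
Reagents that add atoms: none
Why: Heterogeneous catalytic hydrogenation of two 1,2-disubstituted styrene-type alkenes; all geometric isomers converge on one product, and aryl methyl ethers and the diaryl ether are inert under these conditions.

Step 6
Reactants: 10 saturated macrocycle trimethyl ether
Product: 11 the target, the 21-membered trihydroxy diaryl ether cyclophane
Conditions: BBr3 (6 equiv), CH2Cl2, −78 °C to rt; MeOH quench, then aqueous NaHCO3/Na2S2O4 work-up under argon
Reagents that add atoms: none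
Why: Lewis-acid ether cleavage; BBr3 coordinates each methoxy oxygen and bromide attacks the methyl carbon in an SN2 step, while the diaryl ether offers no sp3 carbon and should stay intact. The reducing, oxygen-free work-up keeps the aryloxyhydroquinone of ring B from oxidising to the quinone.

## Compound list

1 | 3-bromo-2-hydroxy-5-methoxybenzaldehyde | COc1cc(Br)c(O)c(C=O)c1 | starting material
2 | 3-bromo-2,5-dimethoxybenzaldehyde | COc1cc(Br)c(OC)c(C=O)c1 | intermediate
3 | 3-hydroxy-5-methoxybenzaldehyde | COc1cc(O)cc(C=O)c1 | starting material
4 | 3-(3-formyl-5-methoxyphenoxy)-2,5-dimethoxybenzaldehyde | COc1cc(C=O)cc(Oc2cc(OC)cc(C=O)c2OC)c1 | intermediate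
5 | 1,12-dibromododecane | BrCCCCCCCCCCCCBr | starting material
6 | dodecane-1,12-diylbis(triphenylphosphonium) dibromide | [Br-].[Br-].c1ccccc1[P+](c1ccccc1)(c1ccccc1)CCCCCCCCCCCC[P+](c1ccccc1)(c1ccccc1)c1ccccc1 | intermediate
7 | C12 bis-ylide, dodecane-1,12-diylidenebis(triphenylphosphorane), formed in the flask | c1ccccc1P(c1ccccc1)(c1ccccc1)=CCCCCCCCCCCC=P(c1ccccc1)(c1ccccc1)c1ccccc1 | intermediate
8 | seco ylide aldehyde: 4 olefinated (Z) at the ring A formyl group, the chain ending in the triphenylphosphonium ylide, ring B formyl group free; formed in the flask | COc1cc(/C=C\CCCCCCCCCCC=P(c2ccccc2)(c2ccccc2)c2ccccc2)cc(Oc2cc(OC)cc(C=O)c2OC)c1 | intermediate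
9 | (1Z,13Z)-macrocyclic diene trimethyl ether: 5-methoxy-1,3-phenylene (ring A) and 2,5-dimethoxy-1,3-phenylene (ring B) joined by an ether oxygen and by a tetradeca-1,13-diene-1,14-diyl bridge, C1 on ring B C3 | COc1cc(/C=C\CCCCCCCCCC/C=C\c2cc(OC)cc3c2OC)cc(O3)c1 | intermediate
10 | saturated macrocycle trimethyl ether: the same two rings joined by the ether oxygen and a tetradecane-1,14-diyl bridge | COc1cc2cc(c1)Oc1cc(OC)cc(c1OC)CCCCCCCCCCCCCC2 | intermediate
11 | target: 5-hydroxy-1,3-phenylene (ring A) and 2,5-dihydroxy-1,3-phenylene (ring B) joined by an ether oxygen and a tetradecane-1,14-diyl bridge | Oc1cc2cc(c1)Oc1cc(O)cc(c1O)CCCCCCCCCCCCCC2 | target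

## Step count and risks

Total step count: 6. Longest linear sequence: 5 steps (steps 1, 2, 4, 5 and 6, from 1); step 3 is a one-step side branch from 5.

**Step 4 (key step).**
- Risk: chain growth and cyclodimerisation may outrun the ring-closing olefination. This happens when the local concentration rises, or when the ylide solution slowly decays in the syringe by adventitious hydrolysis or oxidation and the 1:1 ratio drifts.
- Fallback: the two olefinations are separated, setting out from 4 and 6. An excess of 6 is treated with a substoichiometric amount of KN(SiMe3)2 in THF, so that mainly one phosphonium end becomes an ylide, and this is added to an excess of 4 at −78 °C. The single Wittig reaction should give the ω-formyl phosphonium bromide F1. It is drawn as the ring A alkene; the regioisomer from reaction at the ring B formyl group is equally usable. F1 is separated as a monocationic salt from neutral 4 and from the dication 6. F1 is then added slowly to KOC(CH3)3 in THF at high dilution. Deprotonation gives 8 with no second component present, and the now strictly unimolecular ring-closing olefination comes back to the route at 9.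

**Step 2.**
- Risk: C–O bond formation at the bromide flanked by a methoxy group may be slow. Reductive loss of bromine from 2 and base-induced disproportionation of the formyl groups could then take over during prolonged heating.
- Fallback: the roles of the two rings are exchanged so that the hindered ring B becomes the nucleophile, setting out from 2. Miyaura borylation (bis(pinacolato)diboron, PdCl2(dppf), KOAc, dioxane, 90 °C) should give 2,5-dimethoxy-3-(4,4,5,5-tetramethyl-1,3,2-dioxaborolan-2-yl)benzaldehyde F2. Oxidation with NaBO3·4H2O in THF/water gives 3-hydroxy-2,5-dimethoxybenzaldehyde F3. The same CuI/picolinic acid/K3PO4 coupling is then run with purchased 3-bromo-5-methoxybenzaldehyde F4, an unhindered bromide activated by its meta formyl group, and this comes back to the route at 4.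

**Step 6.**
- Risk: air oxidation of the electron-rich aryloxyhydroquinone to the quinone during work-up and chromatography, and incomplete cleavage of the ring B methoxy group that sits between two substituents. Either would leave a mixture that is hard to purify at the hydroquinone oxidation level.
- Fallback: purification is moved to the quinone oxidation level, setting out from 10. After the BBr3 treatment the crude product is deliberately oxidised with Ag2O (Et2O, MgSO4, rt) to the macrocyclic aryloxyquinone F5, which should be stable to air and chromatography and separable from partly methylated material. Shaking an EtOAc solution of F5 with aqueous Na2S2O4 under argon reduces it and comes back to the route at 11.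

## Further compounds

F1 | step 4 | ω-formyl phosphonium bromide: 4 olefinated (Z) at the ring A formyl group, the chain ending in CH2–PPh3+ Br−, ring B formyl group free | [Br-].COc1cc(/C=C\CCCCCCCCCCC[P+](c2ccccc2)(c2ccccc2)c2ccccc2)cc(Oc2cc(OC)cc(C=O)c2OC)c1
F2 | step 2 | 2,5-dimethoxy-3-(4,4,5,5-tetramethyl-1,3,2-dioxaborolan-2-yl)benzaldehyde | COc1cc(C=O)c(OC)c(B2OC(C)(C)C(C)(C)O2)c1
F3 | step 2 | 3-hydroxy-2,5-dimethoxybenzaldehyde | COc1cc(O)c(OC)c(C=O)c1
F4 | step 2 | 3-bromo-5-methoxybenzaldehyde | COc1cc(Br)cc(C=O)c1
F5 | step 6 | macrocyclic aryloxy-1,4-benzoquinone, the quinone form of the target | O=C1C=C2Oc3cc(O)cc(c3)CCCCCCCCCCCCCCC(=C1)C2=O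
A1 | alternative 1 | racemic 3-(3-bromo-5-methoxyphenoxy)-4-hydroxy-4-[16-(tert-butyldimethylsilyloxy)hexadec-1-en-2-yl]cyclobut-2-en-1-one | O=C1C=C(Oc2cc(OC)cc(Br)c2)C1(O)C(=C)CCCCCCCCCCCCCCO[Si](C)(C)C(C)(C)C
A2 | alternative 1 | 2-(3-bromo-5-methoxyphenoxy)-6-[14-(tert-butyldimethylsilyloxy)tetradecyl]benzene-1,4-diol | Oc1cc(CCCCCCCCCCCCCCO[Si](C)(C)C(C)(C)C)c(O)c(Oc2cc(OC)cc(Br)c2)c1
A3 | alternative 2 | 21-membered aryl macrolactone: the C14 acid chain on ring A esterified with the ring B hydroxyl next to the ether oxygen, both other oxygens as methyl ethers | COc1cc2cc(c1)Oc1cc(OC)ccc1OC(=O)CCCCCCCCCCCCC2
A4 | alternative 2 | 21-membered ortho-hydroxyaryl ketone, C1 of the chain as the carbonyl on ring B C3 | COc1cc2cc(c1)Oc1cc(OC)cc(c1O)C(=O)CCCCCCCCCCCCC2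
A5 | alternative 3 | 2-bromo-6-[14-(3,5-dihydroxyphenyl)tetradecyl]cyclohexa-2,5-diene-1,4-dione | O=C1C=C(Br)C(=O)C(CCCCCCCCCCCCCCc2cc(O)cc(O)c2)=C1
A6 | alternative 3 | 21-membered aryloxy-1,4-benzoquinone, the quinone form of the target | O=C1C=C2Oc3cc(O)cc(c3)CCCCCCCCCCCCCCC(=C1)C2=O
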